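## Analysis of the target

The target (22) is a spiro[chromane-2,2'-bicyclo[2.2.1]heptane]. Benzene ring A is fused to pyran ring B (O1, C2, C3, C4, C4a, C8a), and C2 is also C2' of a 3',3'-dimethylnorbornane, the carbon skeleton of camphene. Ring A is a fully substituted phloroglucinol: ring oxygen at C8a, free hydroxyls at C5 and C7, formyl groups at C6 and C8, and C4 attached at C4a. There are four stereocentres. The bridgeheads C1' (R) and C4' (S) form a fixed pair. The quaternary spiro carbon C2 (R) carries O1 on the endo face and C3 on the exo face of the norbornane. The benzylic carbon C4 (S) carries its isobutyl group on the same side of ring B as C3', the CMe2 carbon. The sensitive points are the two ortho-hydroxy aldehydes, the electron-rich ring, and above all the C2–O1 bond: a tertiary aryl ether beside a quaternary carbon on a norbornane, whose ionisation would allow Wagner–Meerwein shifts and loss of the spiro configuration. The synthesis is hard because the C2–O bond cannot be made by SN2 and not safely by SN1 chemistry, because C4 must be fixed both relative to a spiro centre two bonds away and in the absolute sense, and because aldehydes and free phenols tolerate little of the chemistry needed earlier. The plan rests on the fact that C4 is bonded to C4a, which is ortho to O1 (on C8a), ortho to the C5 oxygen and para to the C7 oxygen. This is the most nucleophilic carbon of a 3,5-dioxygenated phenyl ether, and the two carbons ortho to the ether oxygen are equivalent, so C4–C4a can be closed by electrophilic substitution with C4 arriving as a stereodefined electrophile.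

## Retrosynthetic reasoning

**22 to 21 (C6–CHO and C8–CHO).** The formyl groups are removed first, because aldehydes would not survive the organometallic, radical and hydrogenation steps. C6 and C8 are the only free positions of ring A in 21, so the forward double formylation of the diphenol has no regiochemical question.

**21 to 20 (two O–benzyl bonds).** The phenols are carried as benzyl ethers rather than methyl ethers. Benzyl is removed by hydrogenolysis under neutral conditions, whereas the acids or hot nucleophiles needed for methyl ethers would endanger the C2–O1 bond or the aldehydes. Benzyl survives everything that precedes.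

**20 to 19 to 18 (C–H in place of C–O on the side chain).** The side-chain hydroxyl of 18 is the trace of an epoxide oxygen. It is removed through xanthate 19 by a radical chain, which avoids a cation next to C4 and leaves C4 untouched.

**18 to 17 (C4–C4a).** This is the key cut. It opens ring B at its only bond to a ring A carbon and leaves an arene whose most nucleophilic carbons are the ones needed. C4 becomes an epoxide carbon, so its configuration comes from a reagent-controlled epoxidation. Cutting O1–C2 instead would require substitution at a tertiary neopentylic centre. The forward reaction must open the epoxide at its proximal carbon with inversion without ionising the tertiary ether.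

**17 to 16 (epoxide C–O bonds).** The trans-epoxide comes from the E-alkene by a chiral dioxirane epoxidation. The alkene faces are chosen by the catalyst, and the (2S,3S) epoxide is the one that inverts to 4S.

**16 to 14 and 15 (C=C).** Cross-metathesis attaches the isopropyl terminus late from the volatile alkene 15. This lets the three-carbon tether enter earlier as a simple allyl group.

**14 to 12 and 7 (aryl C–O bond).** The aryl–oxygen bond is cut, not the alkyl–oxygen bond, so the oxygen is already on C2 and the configuration there is never at risk. The hindered alkoxide of 12 is arylated by aryne 13, released from silyl triflate 7. Addition at the aryne carbon remote from the neighbouring benzyloxy group gives exactly the 3,5-dioxygenated pattern.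

**7 to 5 to 2 to 1 (C–Si and O–S bonds).** The ortho-silyl group is placed by carbamate-directed metalation of the carbamate 2 of commercial phenol 1. The carbamate is then exchanged for the triflate.

**12 to 10 and 11 (C2–CH2 bond).** Allyl Grignard 11 adds to ketone 10. Attack on the exo face puts carbon exo and oxygen endo, which is the spiro configuration of 22. Ketone 10 cannot enolise.

**10 to 8 (C=C).** Oxidative cleavage of the exocyclic methylene of (−)-camphene 8 gives 10. The chiral pool thus supplies C1' and C4'.

## Alternatives that were turned down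

**Alternative 1:** This route cuts O1–C2 and C2–C1' at once and builds the norbornane onto the chroman. The precursor is phenol ketone A2, in which a cyclopent-3-enyl group sits on the CMe2 carbon. In the forward step a chloride-donating Lewis acid condenses phenol and ketone to a cyclic aryloxocarbenium ion, one alkene carbon attacks C2, and chloride caps the secondary cation to give chloride A1.
- For it: one operation forms the C–O bond, a C–C bond, the spiro centre and the bicycle, and no chiral-pool terpene is needed. In bonds per step it is stronger than the chosen route.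
- Against it: three stereocentres (C2, C1', C4') must be set relative to C4 by one isobutyl group in a 1,3 relationship. The two alkene carbons of the cyclopentene are diastereotopic and either can attack. The oxocarbenium ion can instead lose a proton from C3. The 2-norbornyl cation can undergo hydride and Wagner–Meerwein shifts, or fragment back, before chloride arrives. A2 itself needs C4 set enantioselectively beside a hindered α-quaternary ketone, and A1 needs an extra dechlorination.
- Comparison: the chosen route forms fewer bonds in its key step, but each stereocentre is set by one well-understood element: the terpene for C1' and C4', exo addition for C2, the epoxide for C4.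

**Alternative 2:** This route cuts C4–C4a and O1–C2 and keeps a C3=C4 double bond. Phloroglucinol A5 adds through carbon to the carbonyl of enone A4 (from 10). Loss of water gives a 1-oxatriene, which closes by oxa-6π electrocyclisation to 2H-chromene A3. Hydrogenation and double formylation would finish the synthesis.
- For it: it is much the shortest route and needs no protecting groups; in step economy it is clearly stronger than the chosen route. Hydrogenation of A3 from the face opposite C3' should also give the required C4 configuration.
- Against it: the spiro configuration is set when the phenolic oxygen bonds to the norbornylidene carbon. Like other additions to that carbon, this should prefer the exo face, which places O1 exo, the opposite of the target. The closure is reversible, so the result would drift to whichever epimer is more stable. The hindered, poorly electrophilic ketone of A4 also invites conjugate pathways and multiple annulation on the three equivalent positions of A5.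
- Comparison: the chosen route is longer, but it makes C2 by C–C bond formation from the exo face, which places oxygen endo by default.

**Alternative 3:** This route cuts C2–C1' and C3'–C4' and builds the norbornane by cycloaddition onto a finished chroman. One-electron oxidation of enol ether A7 to its cation radical lets cyclopentadiene A8 add across the exocyclic C2=CMe2 bond to give norbornene A6. Hydrogenation and the end game follow.
- For it: it forms the two adjacent quaternary carbons C2 and C3' in one step, which no thermal cycloaddition would do, and it is convergent. On that point it is bolder and more direct than the chosen route.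
- Against it: a tetrasubstituted enol ether is a very hindered dienophile. The oxidant must select the enol ether over the trialkoxyarene and over A8, which dimerises under such conditions. The diene must choose one face of the enol ether (directed only by C4, two bonds away) and one orientation (O1 endo or exo to the new bicycle), so up to four diastereomers can form with no strong bias for O1 endo. The absolute configuration of the norbornane would follow only indirectly from C4, and A7 needs a lactone olefination.
- Comparison: the chosen route avoids all of these selectivity questions by taking the bicycle from 8.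

Key step: step 9

Assumption: (−)-camphene is taken as the (1S,4R) enantiomer. Commercial material is often not enantiopure; material from the minor enantiomer becomes a diastereomer after the reagent-controlled epoxidation (step 8) and should be separable from then on.

## Route

Step 1
Reactants: 1 3,5-bis(benzyloxy)phenol
Product: 2 3,5-bis(benzyloxy)phenyl N-(propan-2-yl)carbamate
Conditions: iPrNCO, Et3N (cat.), CH2Cl2, rt
Reagents that add atoms: isopropyl isocyanate, CC(C)N=C=O
Why: Base-catalysed addition of the phenol to the isocyanate (carbamoylation) gives an N-monosubstituted carbamate, which directs ortho-metalation and can later be removed under mild base.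

Step 2
Reactants: 2 3,5-bis(benzyloxy)phenyl N-(propan-2-yl)carbamate
Product: 5 3,5-bis(benzyloxy)-2-(trimethylsilyl)phenyl N-(propan-2-yl)carbamate, via N-silyl carbamate 3 (not isolated), via C-silylated N-silyl carbamate 4 (not isolated)
Conditions: TBSOTf, TMEDA, Et2O, 0 °C → rt; n-BuLi, TMEDA, −78 °C; TMSCl, −78 °C → rt; aq. NaHSO4
Reagents that add atoms: chlorotrimethylsilane, C[Si](C)(C)Cl
Why: N-silylation in the flask masks the N–H; the O-carbamate and the neighbouring benzyloxy group then direct lithiation to the carbon between them (directed ortho-metalation), which at −78 °C should outrun deprotonation of the benzylic CH2 groups; the aryllithium is C-silylated and the N–Si bond is hydrolysed at work-up.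

Step 3
Reactants: 5 3,5-bis(benzyloxy)-2-(trimethylsilyl)phenyl N-(propan-2-yl)carbamate
Product: 7 3,5-bis(benzyloxy)-2-(trimethylsilyl)phenyl trifluoromethanesulfonate, via ortho-silyl phenol 6 (not isolated)
Conditions: DBU, Et2NH, MeCN, 40 °C; then PhNTf2, rt
Reagents that add atoms: N-phenylbis(trifluoromethanesulfonimide), O=S(=O)(N(c1ccccc1)S(=O)(=O)C(F)(F)F)C(F)(F)F
Why: DBU deprotonates the carbamate N–H and the anion expels the phenoxide (E1cB cleavage), the isocyanate being trapped by diethylamine; the phenoxide is triflated in the same flask to give the ortho-silylaryl triflate aryne precursor.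

Step 4
Reactants: 8 (−)-camphene, (1S,4R)-2,2-dimethyl-3-methylidenebicyclo[2.2.1]heptane
Product: 10 (1R,4S)-3,3-dimethylbicyclo[2.2.1]heptan-2-one (camphenilone), via ozonide 9 (not isolated)
Conditions: O3, CH2Cl2, −78 °C; then Me2S, −78 °C → rt
Reagents that add atoms: ozone, [O-][O+]=O
Why: Ozonolysis of the 1,1-disubstituted exocyclic alkene with reductive work-up gives the ketone; the bridgehead stereocentres are not touched, and the ketone cannot enolise (quaternary carbon on one side, bridgehead on the other).

Step 5
Reactants: 10 (1R,4S)-3,3-dimethylbicyclo[2.2.1]heptan-2-one; 11 allylmagnesium bromide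
Product: 12 (1R,2R,4S)-3,3-dimethyl-2-(prop-2-en-1-yl)bicyclo[2.2.1]heptan-2-ol (allyl exo; hydroxyl endo)
Conditions: THF/Et2O, −78 → 0 °C; aq. NH4Cl
Reagents that add atoms: none
Why: Grignard 1,2-addition to a non-enolisable ketone; as for other 7-unsubstituted norbornan-2-ones, the reagent should approach the exo face (the endo face is screened by the C5–C6 bridge hydrogens and the endo methyl), so carbon becomes exo and oxygen endo, the configuration needed at spiro carbon C2.

Step 6
Reactants: 12 (1R,2R,4S)-3,3-dimethyl-2-(prop-2-en-1-yl)bicyclo[2.2.1]heptan-2-ol; 7 3,5-bis(benzyloxy)-2-(trimethylsilyl)phenyl trifluoromethanesulfonate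
Product: 14 (1R,2R,4S)-2-[3,5-bis(benzyloxy)phenoxy]-3,3-dimethyl-2-(prop-2-en-1-yl)bicyclo[2.2.1]heptane, via aryne 13 (not isolated)
Conditions: KH (0.2 equiv), 18-crown-6, THF, 0 °C; then 7 (1.5 equiv, slow addition), KF, −20 → 0 °C
Reagents that add atoms: none
Why: Fluoride removes the silyl group and triflate leaves to give aryne 13; the alkoxide of 12 adds to the aryne carbon remote from the adjacent benzyloxy group (the usual regiochemistry of 3-alkoxyarynes, with the negative charge developing next to the inductively withdrawing oxygen), and the aryl anion is protonated by further 12, which carries the chain (nucleophilic addition of an alkoxide to an aryne); the carbinol carbon is not involved, so C2 keeps its configuration.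

Step 7
Reactants: 14 (1R,2R,4S)-2-[3,5-bis(benzyloxy)phenoxy]-3,3-dimethyl-2-(prop-2-en-1-yl)bicyclo[2.2.1]heptane; 15 3-methylbut-1-ene
Product: 16 (1R,2R,4S)-2-[3,5-bis(benzyloxy)phenoxy]-3,3-dimethyl-2-[(2E)-4-methylpent-2-en-1-yl]bicyclo[2.2.1]heptane
Conditions: 15 (excess), second-generation Grubbs catalyst RuCl2(=CHPh)(PCy3)(H2IMes) (5 mol%), CH2Cl2, 40 °C, sealed tube
Reagents that add atoms: none
Why: Olefin cross-metathesis of a terminal alkene with an excess of a volatile α-branched partner; reversible secondary metathesis and the bulk of the isopropyl group should favour the E-alkene, which is needed pure because a Z-alkene would lead to a cis-epoxide.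

Step 8
Reactants: 16 (1R,2R,4S)-2-[3,5-bis(benzyloxy)phenoxy]-3,3-dimethyl-2-[(2E)-4-methylpent-2-en-1-yl]bicyclo[2.2.1]heptane
Product: 17 (1R,2R,4S)-2-[3,5-bis(benzyloxy)phenoxy]-3,3-dimethyl-2-{[(2S,3S)-3-(propan-2-yl)oxiran-2-yl]methyl}bicyclo[2.2.1]heptane
Conditions: L-fructose-derived Shi ketone (enantiomer of the usual catalyst, 0.3 equiv), Oxone (2KHSO5·KHSO4·K2SO4), K2CO3, Bu4NHSO4, Na2B4O7/Na2H2EDTA buffer, MeCN–CH2(OMe)2–H2O, 0 °C
Reagents that add atoms: potassium peroxymonosulfate (active component of Oxone), [K+].[O-]S(=O)(=O)OO
Why: Shi epoxidation: the chiral dioxirane transfers oxygen through a spiro transition state; the D-fructose-derived ketone gives (R,R)-epoxides from E-1,2-disubstituted alkenes, so its enantiomer is used to obtain the (2S,3S)-epoxide; the face is chosen by the catalyst because the nearest substrate stereocentre is two bonds from the alkene.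

Step 9
Reactants: 17 (1R,2R,4S)-2-[3,5-bis(benzyloxy)phenoxy]-3,3-dimethyl-2-{[(2S,3S)-3-(propan-2-yl)oxiran-2-yl]methyl}bicyclo[2.2.1]heptane
Product: 18 (1S)-1-[(1'R,2R,4S,4'S)-5,7-bis(benzyloxy)-3',3'-dimethylspiro[chromane-2,2'-bicyclo[2.2.1]heptan]-4-yl]-2-methylpropan-1-ol
Conditions: BF3·OEt2 (0.3 equiv), CH2Cl2, −78 → −40 °C; aq. NaHCO3
Reagents that add atoms: none
Why: The Lewis acid coordinates the epoxide oxygen, the arene carbon ortho to the ether oxygen (also ortho to one benzyloxy group and para to the other) attacks the proximal epoxide carbon from the side opposite its C–O bond, and proton loss restores the arene (intramolecular Friedel–Crafts alkylation; the closest known type is the acid-promoted epoxy-arene cyclisation to chromans and tetralins). Ring B closes in the 6-exo-tet mode, the breaking C–O bond lying outside the new ring. C4 is set by stereospecific anti opening: inversion at the proximal carbon of the (2S,3S)-epoxide gives 4S, so the controlling element is the epoxide configuration from step 8, while the distal carbon keeps its oxygen with retention. Three selectivities are needed. On the arene, the two carbons ortho to the ether oxygen are interchanged by rotation about the aryl–O bond and are the only ones the tether can reach. Between the epoxide carbons, attack at the distal one would be a 7-endo closure at a carbon screened by the isopropyl group, so the proximal carbon should be preferred. In chemoselectivity, the epoxide oxygen is more basic than the hindered aryl ether oxygen, and a substoichiometric Lewis acid at −78 °C should leave the tertiary C2–O bond un-ionised and give hydride shifts little time. A chair-like transition state with the side chain and C3' both equatorial is available for this diastereomer, so reagent control and ring conformation are matched.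

Step 10
Reactants: 18 (1S)-1-[(1'R,2R,4S,4'S)-5,7-bis(benzyloxy)-3',3'-dimethylspiro[chromane-2,2'-bicyclo[2.2.1]heptan]-4-yl]-2-methylpropan-1-ol
Product: 19 O-{(1S)-1-[(1'R,2R,4S,4'S)-5,7-bis(benzyloxy)-3',3'-dimethylspiro[chromane-2,2'-bicyclo[2.2.1]heptan]-4-yl]-2-methylpropyl} S-methyl carbonodithioate
Conditions: NaH, imidazole (cat.), THF, 0 °C → rt; CS2; then MeI
Reagents that add atoms: carbon disulfide, S=C=S; iodomethane, CI
Why: The alkoxide adds to CS2 and the dithiocarbonate is S-methylated (xanthate formation, the first half of a Barton–McCombie deoxygenation); no stereocentre is affected and the tertiary ether is inert to base.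

Step 11
Reactants: 19 O-{(1S)-1-[(1'R,2R,4S,4'S)-5,7-bis(benzyloxy)-3',3'-dimethylspiro[chromane-2,2'-bicyclo[2.2.1]heptan]-4-yl]-2-methylpropyl} S-methyl carbonodithioate
Product: 20 (1'R,2R,4S,4'S)-5,7-bis(benzyloxy)-3',3'-dimethyl-4-(2-methylpropyl)spiro[chromane-2,2'-bicyclo[2.2.1]heptane]
Conditions: Bu3SnH, AIBN (cat.), toluene, 110 °C
Reagents that add atoms: none
Why: Barton–McCombie deoxygenation: the stannyl radical adds to the thiocarbonyl, β-scission gives a secondary alkyl radical, and hydrogen transfer from Bu3SnH should be faster than any aryl shift; the carbinol stereocentre is erased on purpose and C4 is not involved.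

Step 12
Reactants: 20 (1'R,2R,4S,4'S)-5,7-bis(benzyloxy)-3',3'-dimethyl-4-(2-methylpropyl)spiro[chromane-2,2'-bicyclo[2.2.1]heptane]
Product: 21 (1'R,2R,4S,4'S)-3',3'-dimethyl-4-(2-methylpropyl)spiro[chromane-2,2'-bicyclo[2.2.1]heptane]-5,7-diol
Conditions: H2 (1 atm), Pd/C (10% palladium on carbon), EtOAc–MeOH, rt
Reagents that add atoms: none
Why: Hydrogenolysis of the two aryl benzyl ethers under neutral conditions; the molecule has no alkene, and the C2–O1 bond is not benzylic and is not cleaved; the air-sensitive diphenol is used directly.

Step 13
Reactants: 21 (1'R,2R,4S,4'S)-3',3'-dimethyl-4-(2-methylpropyl)spiro[chromane-2,2'-bicyclo[2.2.1]heptane]-5,7-diol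
Product: 22 (1'R,2R,4S,4'S)-5,7-dihydroxy-3',3'-dimethyl-4-(2-methylpropyl)spiro[chromane-2,2'-bicyclo[2.2.1]heptane]-6,8-dicarbaldehyde
Conditions: Cl2CHOMe (5 equiv), TiCl4 (6 equiv), CH2Cl2, −78 → 0 °C; then ice, 1 M HCl
Reagents that add atoms: dichloromethyl methyl ether, COC(Cl)Cl; water, O
Why: Rieche formylation: the titanium phenoxides direct the chloromethoxycarbenium electrophile to C6 and C8, the only free ring positions, each flanked by oxygen on both sides, and hydrolysis of the α-chloro ethers at work-up releases the two aldehydes; double formylation of free 5,7-dihydroxychromans with a tertiary ring oxygen is a known use of this reaction.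

## Compound list

1 | 3,5-bis(benzyloxy)phenol | Oc1cc(OCc2ccccc2)cc(OCc2ccccc2)c1 | starting material
2 | 3,5-bis(benzyloxy)phenyl N-(propan-2-yl)carbamate | CC(C)NC(=O)Oc1cc(OCc2ccccc2)cc(OCc2ccccc2)c1 | intermediate
3 | 3,5-bis(benzyloxy)phenyl N-(tert-butyldimethylsilyl)-N-(propan-2-yl)carbamate | CC(C)N(C(=O)Oc1cc(OCc2ccccc2)cc(OCc2ccccc2)c1)[Si](C)(C)C(C)(C)C | intermediate (not isolated)
4 | 3,5-bis(benzyloxy)-2-(trimethylsilyl)phenyl N-(tert-butyldimethylsilyl)-N-(propan-2-yl)carbamate | CC(C)N(C(=O)Oc1cc(OCc2ccccc2)cc(OCc2ccccc2)c1[Si](C)(C)C)[Si](C)(C)C(C)(C)C | intermediate (not isolated)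
5 | 3,5-bis(benzyloxy)-2-(trimethylsilyl)phenyl N-(propan-2-yl)carbamate | CC(C)NC(=O)Oc1cc(OCc2ccccc2)cc(OCc2ccccc2)c1[Si](C)(C)C | intermediate
6 | 3,5-bis(benzyloxy)-2-(trimethylsilyl)phenol | Oc1cc(OCc2ccccc2)cc(OCc2ccccc2)c1[Si](C)(C)C | intermediate (not isolated)
7 | 3,5-bis(benzyloxy)-2-(trimethylsilyl)phenyl trifluoromethanesulfonate | C[Si](C)(C)c1c(OS(=O)(=O)C(F)(F)F)cc(OCc2ccccc2)cc1OCc1ccccc1 | intermediate
8 | (−)-camphene, (1S,4R)-2,2-dimethyl-3-methylidenebicyclo[2.2.1]heptane | C=C2[C@@H]1CC[C@@H](C1)C2(C)C | starting material
9 | camphene ozonide, spiro-1,2,4-trioxolane on the former alkene carbons (epimers at the trioxolane carbon) | C1OC2(OO1)[C@@H]3CC[C@@H](C3)C2(C)C | intermediate (not isolated)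
10 | (1R,4S)-3,3-dimethylbicyclo[2.2.1]heptan-2-one (camphenilone) | O=C2[C@@H]1CC[C@@H](C1)C2(C)C | intermediate
11 | allylmagnesium bromide | C=CC[Mg]Br | starting material
12 | (1R,2R,4S)-3,3-dimethyl-2-(prop-2-en-1-yl)bicyclo[2.2.1]heptan-2-ol (allyl exo, hydroxyl endo) | C=CC[C@@]2(O)[C@@H]1CC[C@@H](C1)C2(C)C | intermediate
13 | 3,5-bis(benzyloxy)benzyne (1,2-didehydro-3,5-bis(benzyloxy)benzene) | C1#CC(OCc2ccccc2)=CC(OCc2ccccc2)=C1 | intermediate (not isolated)
14 | (1R,2R,4S)-2-[3,5-bis(benzyloxy)phenoxy]-3,3-dimethyl-2-(prop-2-en-1-yl)bicyclo[2.2.1]heptane (aryloxy endo) | C=CC[C@@]2(Oc3cc(OCc4ccccc4)cc(OCc4ccccc4)c3)[C@@H]1CC[C@@H](C1)C2(C)C | intermediate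
15 | 3-methylbut-1-ene | CC(C)C=C | starting material
16 | (1R,2R,4S)-2-[3,5-bis(benzyloxy)phenoxy]-3,3-dimethyl-2-[(2E)-4-methylpent-2-en-1-yl]bicyclo[2.2.1]heptane | CC(C)/C=C/C[C@@]2(Oc3cc(OCc4ccccc4)cc(OCc4ccccc4)c3)[C@@H]1CC[C@@H](C1)C2(C)C | intermediate
17 | (1R,2R,4S)-2-[3,5-bis(benzyloxy)phenoxy]-3,3-dimethyl-2-{[(2S,3S)-3-(propan-2-yl)oxiran-2-yl]methyl}bicyclo[2.2.1]heptane (trans-epoxide) | CC(C)[C@@H]1O[C@H]1C[C@@]2(Oc3cc(OCc4ccccc4)cc(OCc4ccccc4)c3)[C@@H]1CC[C@@H](C1)C2(C)C | intermediate
18 | (1S)-1-[(1'R,2R,4S,4'S)-5,7-bis(benzyloxy)-3',3'-dimethylspiro[chromane-2,2'-bicyclo[2.2.1]heptan]-4-yl]-2-methylpropan-1-ol | CC(C)[C@H](O)[C@H]1C[C@@]2(Oc3cc(OCc4ccccc4)cc(OCc4ccccc4)c31)[C@@H]1CC[C@@H](C1)C2(C)C | intermediate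
19 | S-methyl xanthate of 18, O-{(1S)-1-[(1'R,2R,4S,4'S)-5,7-bis(benzyloxy)-3',3'-dimethylspiro[chromane-2,2'-bicyclo[2.2.1]heptan]-4-yl]-2-methylpropyl} S-methyl carbonodithioate | CC(C)[C@H](OC(=S)SC)[C@H]1C[C@@]2(Oc3cc(OCc4ccccc4)cc(OCc4ccccc4)c31)[C@@H]1CC[C@@H](C1)C2(C)C | intermediate
20 | (1'R,2R,4S,4'S)-5,7-bis(benzyloxy)-3',3'-dimethyl-4-(2-methylpropyl)spiro[chromane-2,2'-bicyclo[2.2.1]heptane] | CC(C)C[C@H]1C[C@@]2(Oc3cc(OCc4ccccc4)cc(OCc4ccccc4)c31)[C@@H]1CC[C@@H](C1)C2(C)C | intermediate
21 | (1'R,2R,4S,4'S)-3',3'-dimethyl-4-(2-methylpropyl)spiro[chromane-2,2'-bicyclo[2.2.1]heptane]-5,7-diol | CC(C)C[C@H]1C[C@@]2(Oc3cc(O)cc(O)c31)[C@@H]1CC[C@@H](C1)C2(C)C | intermediate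
22 | (1'R,2R,4S,4'S)-5,7-dihydroxy-3',3'-dimethyl-4-(2-methylpropyl)spiro[chromane-2,2'-bicyclo[2.2.1]heptane]-6,8-dicarbaldehyde | CC(C)C[C@H]1C[C@@]2(Oc3c(C=O)c(O)c(C=O)c(O)c31)[C@@H]1CC[C@@H](C1)C2(C)C | target

## Step count and least certain steps

Total: 13 steps. Longest linear sequence: 11 steps (steps 1–3 and 6–13, from phenol 1). The terpene branch (steps 4 and 5) joins at step 6.

**Step 9 (key step).** The activated epoxide may be diverted before the arene reaches it. The likely processes are a 1,2-hydride shift to a ketone (Meinwald rearrangement), or coordination of the Lewis acid to the ether oxygen with ionisation of the tertiary C2–O bond followed by elimination or Wagner–Meerwein shift. Neither epoxide carbon is cation-stabilised, so the opening needs real electrophilic assistance. Fallback: set out from alkene 16 and activate the C=C bond with an iodonium source (bis(pyridine)iodonium tetrafluoroborate, HBF4·OEt2, CH2Cl2, −60 °C). The arene should open the iodonium ion at the proximal carbon in the same 6-exo sense, with anti addition, to give (1'R,2R,4S,4'S)-5,7-bis(benzyloxy)-4-[(1S)-1-iodo-2-methylpropyl]-3',3'-dimethylspiro[chromane-2,2'-bicyclo[2.2.1]heptane] F1. Radical reduction (Bu3SnH, AIBN, toluene, 80 °C) removes iodine and returns to the route at 20; steps 8 to 11 are then not needed. In this variant C4 is set by the substrate and no longer by a reagent: the chair-like closure with side chain and C3' both equatorial should favour the required epimer, and any C4 epimer would have to be removed at 20.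

**Step 6.** The aryne may be consumed by faster processes than addition of the very hindered alkoxide: ene reaction with the allyl group, ring opening of THF, or oligomerisation. Fallback: go from 12 to 14 by ligand coupling at iodine. The sodium alkoxide of 12 (NaH, toluene, rt → 50 °C) is treated with [3,5-bis(benzyloxy)phenyl](2,4,6-trimethoxyphenyl)iodonium 4-methylbenzenesulfonate F2, made in one operation from 1,3-bis(benzyloxy)-5-iodobenzene, mCPBA, TsOH and 1,3,5-trimethoxybenzene. The less electron-rich, less hindered aryl group should be transferred to oxygen, and the route is rejoined at 14. Even if part of the reaction ran through the aryne, the same ether would result.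

**Step 13.** TiCl4 may ionise the C2–O1 bond once C8 carries a formyl group that can chelate the metal next to O1, leading to ring opening and skeletal rearrangement. The reaction may also stall after the first formylation, because the ring is then deactivated. Fallback: set out from 20 and introduce the carbons before deprotection. NBS (2.2 equiv, MeCN, 0 °C) should brominate C6 and C8, the only free positions, to give (1'R,2R,4S,4'S)-5,7-bis(benzyloxy)-6,8-dibromo-3',3'-dimethyl-4-(2-methylpropyl)spiro[chromane-2,2'-bicyclo[2.2.1]heptane] F3. Double bromine–lithium exchange (t-BuLi, THF, −78 °C) and quenching with DMF gives (1'R,2R,4S,4'S)-5,7-bis(benzyloxy)-3',3'-dimethyl-4-(2-methylpropyl)spiro[chromane-2,2'-bicyclo[2.2.1]heptane]-6,8-dicarbaldehyde F4. Hydrogenolysis (H2, Pd/C, EtOAc, stopped when F4 is consumed so the aldehydes are not reduced) gives 22 directly.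

**Step 2.** n-BuLi/TMEDA may deprotonate a benzylic OCH2 group, which then undergoes [1,2]-Wittig rearrangement, in competition with ring lithiation. Fallback: set out from 1 and use halogen–metal exchange in place of deprotonation. NBS (CH2Cl2, −78 °C) gives 2-bromo-3,5-bis(benzyloxy)phenol F5, which is freed from its para-bromo isomer. (Me3Si)2NH (THF, 65 °C) gives [2-bromo-3,5-bis(benzyloxy)phenoxy]trimethylsilane F6. n-BuLi at −78 °C effects bromine–lithium exchange, much faster than benzylic deprotonation, followed by 1,3 migration of silicon from oxygen to carbon (retro-Brook), and Tf2O then gives 7.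

**Step 5.** Facial selectivity may be poor. Allylmagnesium halides react through a six-membered transition state at rates near diffusion control and discriminate less between the faces than other organometallics, and each face of 10 carries one methyl group. The endo-allyl epimer would lead to the C2 epimer of everything that follows, and must be removed at 12. Fallback: set out from 10 and build the allyl group in two C–C bond formations. Dimethylsulfonium methylide (Me3SI, n-BuLi, THF, −10 °C → rt), a smaller and less reactive nucleophile, should add from the exo face and close irreversibly to (1R,2R,4S)-3,3-dimethylspiro[bicyclo[2.2.1]heptane-2,2'-oxirane] F7 (CH2 exo, oxygen endo). Vinylmagnesium bromide with catalytic CuI (THF, −20 °C → rt) opens F7 at its CH2 carbon and gives 12.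

## Further compounds

F1 | step 9 | (1'R,2R,4S,4'S)-5,7-bis(benzyloxy)-4-[(1S)-1-iodo-2-methylpropyl]-3',3'-dimethylspiro[chromane-2,2'-bicyclo[2.2.1]heptane] | CC(C)[C@H](I)[C@H]1C[C@@]2(Oc3cc(OCc4ccccc4)cc(OCc4ccccc4)c31)[C@@H]1CC[C@@H](C1)C2(C)C
F2 | step 6 | [3,5-bis(benzyloxy)phenyl](2,4,6-trimethoxyphenyl)iodonium 4-methylbenzenesulfonate | COc1cc(OC)c([I+]c2cc(OCc3ccccc3)cc(OCc3ccccc3)c2)c(OC)c1.Cc1ccc(cc1)S(=O)(=O)[O-]
F3 | step 13 | (1'R,2R,4S,4'S)-5,7-bis(benzyloxy)-6,8-dibromo-3',3'-dimethyl-4-(2-methylpropyl)spiro[chromane-2,2'-bicyclo[2.2.1]heptane] | CC(C)C[C@H]1C[C@@]2(Oc3c(Br)c(OCc4ccccc4)c(Br)c(OCc4ccccc4)c31)[C@@H]1CC[C@@H](C1)C2(C)C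
F4 | step 13 | (1'R,2R,4S,4'S)-5,7-bis(benzyloxy)-3',3'-dimethyl-4-(2-methylpropyl)spiro[chromane-2,2'-bicyclo[2.2.1]heptane]-6,8-dicarbaldehyde | CC(C)C[C@H]1C[C@@]2(Oc3c(C=O)c(OCc4ccccc4)c(C=O)c(OCc4ccccc4)c31)[C@@H]1CC[C@@H](C1)C2(C)C
F5 | step 2 | 2-bromo-3,5-bis(benzyloxy)phenol | Oc1cc(OCc2ccccc2)cc(OCc2ccccc2)c1Br
F6 | step 2 | [2-bromo-3,5-bis(benzyloxy)phenoxy]trimethylsilane | C[Si](C)(C)Oc1cc(OCc2ccccc2)cc(OCc2ccccc2)c1Br
F7 | step 5 | (1R,2R,4S)-3,3-dimethylspiro[bicyclo[2.2.1]heptane-2,2'-oxirane] (oxygen endo) | C1O[C@@]12[C@@H]3CC[C@@H](C3)C2(C)C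
A1 | alternative 1 | 6'-exo-chloro-5,7-dimethoxy-3',3'-dimethyl-4-(2-methylpropyl)spiro[chromane-2,2'-bicyclo[2.2.1]heptane] (configuration as in the SMILES) | CC(C)C[C@H]1C[C@@]2(Oc3cc(OC)cc(OC)c31)[C@@H]1[C@@H](Cl)C[C@@H](C1)C2(C)C
A2 | alternative 1 | (5S)-2-(cyclopent-3-en-1-yl)-5-(2-hydroxy-4,6-dimethoxyphenyl)-2,7-dimethyloctan-3-one | CC(C)C[C@@H](CC(=O)C(C)(C)C1CC=CC1)c1c(O)cc(OC)cc1OC
A3 | alternative 2 | 3',3'-dimethyl-4-(2-methylpropyl)spiro[2H-chromene-2,2'-bicyclo[2.2.1]heptane]-5,7-diol (configuration as in the SMILES) | CC(C)CC1=C[C@@]2(Oc3cc(O)cc(O)c31)[C@@H]1CC[C@@H](C1)C2(C)C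
A4 | alternative 2 | 1-[(1R,4S)-3,3-dimethylbicyclo[2.2.1]heptan-2-ylidene]-4-methylpentan-2-one | CC(C)CC(=O)C=C1[C@@H]2CC[C@@H](C2)C1(C)C
A5 | alternative 2 | benzene-1,3,5-triol (phloroglucinol) | Oc1cc(O)cc(O)c1
A6 | alternative 3 | 5,7-dimethoxy-3',3'-dimethyl-4-(2-methylpropyl)spiro[chromane-2,2'-bicyclo[2.2.1]hept-5'-ene] (configuration as in the SMILES) | CC(C)C[C@H]1C[C@@]2(Oc3cc(OC)cc(OC)c31)[C@@H]1C=C[C@@H](C1)C2(C)C
A7 | alternative 3 | (4S)-5,7-dimethoxy-4-(2-methylpropyl)-2-(propan-2-ylidene)chromane | CC(C)C[C@H]1CC(=C(C)C)Oc2cc(OC)cc(OC)c21
A8 | alternative 3 | cyclopenta-1,3-diene | C1=CC=CC1
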